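Saturday's closed flask and Monday's tank take the same charge and the same 50 s (in Monday's tank, on average), so it is easy to expect the same yield from both.

common to all: coupling partner 1.50 mM; free catalyst 10 µM

| run | substrate | remark | time |
|---|---|---|---|
| Monday's | 0.0010 M | a single well-mixed tank run continuously and read at steady state, 50 s in it on average |  |
| Wednesday's | 0.0010 M (fed, over 50.0 s) | all but substrate at the start; substrate goes in evenly over 50.0 s, the run ends at 50 s | 50 s |
| Saturday's | 0.0010 M | everything together in a closed stirred flask, run for 50 s | 50 s |
| Tuesday's | 0.0010 M | one stirred flow tank at steady state, fed with the mixture as stated, mean residence time 500 s |  |

    substrate + free catalyst → catalyst intermediate A (k1 = 16000 /M/s)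
    coupling partner + catalyst intermediate A → catalyst intermediate B (k2 = 29000 /M/s)
    catalyst intermediate B ⇌ by-product + catalyst intermediate C (K3 = 4.7 × 10⁻⁴ M, k3 = 360 /s)
    catalyst intermediate C ⇌ catalyst intermediate D (K4 = 0.14, k4 = 5300 /s)
    catalyst intermediate D → free catalyst + target (k5 = 58 /s)
    2 coupling partner → self-condensation product (k6 = 850 /M/s)
    substrate + by-product → side product (k7 = 23 /M/s)

* the set-up with the highest amount of target at the outlet or at the end, in percent of the substrate put in ("none" if the first two lie within 2 percentage points) (Monday's / Wednesday's / Saturday's / Tuesday's / none)
* amount of target at the outlet or at the end, in percent of the substrate put in, Monday's
* amount of target at the outlet or at the end, in percent of the substrate put in, Wednesday's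
* amount of target at the outlet or at the end, in percent of the substrate put in, Saturday's
* amount of target at the outlet or at the end, in percent of the substrate put in, Tuesday's

- a step written with two of one species runs at k times the square of its concentration and takes two of it each time
- the stated concentrations are those of everything mixed, before any reaction; amounts are the same in each set-up
- the feed brings no volume worth counting
- run time (Wednesday's): 50 s

Begin by asking what Saturday's closed flask can reach at its end. The coupling partner has two ways out: it can couple on catalyst intermediate A, which is pseudo-first-order in partner while that intermediate holds steady, or it can self-condense, which is second order. At the charge, its first half-life by self-condensation is 0.392 s. That is shorter than the 4.3 s half-life of substrate by step 1, with the other concentrations held at their charge. So you should ask how much partner the catalyst can catch before self-condensation takes it.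

My reckoning rests on the crossover level: the partner concentration at which self-condensation removes partner as fast as coupling does, with the full catalyst charge sitting as intermediate A. It equals the coupling constant times the catalyst charge, divided by twice the self-condensation constant, which gives 0.171 mM. Saturday's flask starts 8.79 times above that level. At any moment, the coupling share of the partner being consumed cannot exceed the crossover level divided by the sum of that level and the partner concentration. Adding this up as the partner falls gives a ceiling for Saturday's flask of the crossover level times ln(1 + charge/crossover level), or 38.9% of the substrate. You should treat this as a ceiling, not a yield, and my reckoning stops there.

In Monday's tank the partner enters a mixture that has already reacted. Even with coupling ignored, balancing flow against self-condensation puts the partner at 0.127 mM, which is below the crossover level. Tuesday's tank, with ten times the residence time, gives 0.0414 mM by the same balance, a lower level than in Monday's tank. I therefore expect the order Saturday's, Monday's, Tuesday's, but I put no yield on the tanks.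

The forecast gives 58% for Monday's, 9% for Wednesday's, 17% for Saturday's and 86% for Tuesday's, and it names Tuesday's, on the ground that “The flow tanks keep it fed continuously at low concentration”. My ceiling for Saturday's flask does not give its number; it stands above it.

The simulation gives 58.7% for Monday's tank, 8.50% for Wednesday's run, 18.3% for Saturday's flask and 85.7% for Tuesday's tank, so Tuesday's comes first. Saturday's flask reads 18.3% at 500 s. Its yield lies below the ceiling built on the crossover level of 0.171 mM, at 47.0% of it. Wednesday's run starts with the same partner and catalyst, so the same 38.9% applies there, and its yield lies below that, reading 8.50% at the end and 8.50% at 500 s.

The numbers of this flask were set for the occasion; the rest is arithmetic.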